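**Retrosynthetic overview**
1. The last C–C bond is C1'–C2', made by sp3–sp2 Negishi coupling of a 5-(iodomethyl)cyclohexenone (ring fragment 15) with an E,E-iododiene lactone (chain fragment 37); the C4 hydroxyl is then released.
2. The strategy rests on the 2,3-dimethoxycyclohex-2-enone ring carrying O4 and the C5 substituent cis on neighbouring carbons, with C1' a plain CH2 between C5 and the E-C2'=C3' alkene and C6 an epimerisable CH beside the C1 ketone. C5–C1' is therefore traced back to radical closure of a temporary O4–Si–C1' tether on a cyclohexadienol ketal.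
3. That dienol comes by CBS reduction of a quinone monoketal, itself made by oxidative dearomatisation of a trimethoxymethylphenol derived from 2,3,4-trimethoxybenzaldehyde.
4. The chain fragment comes from (R)-epichlorohydrin and a silylacetylene through two methylalumination/iodination cycles linked by a homopropargylzinc coupling, then oxirane opening with dilithioacetate and trans-selective lactone methylation.
5. Ring order: carbocycle (from the arene), temporary oxasilolane (closed in the key step, removed by Tamao–Fleming oxidation), butyrolactone (closed on the chain fragment); the fragments are joined last.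

Key step: step 6

Remark: locants are those of the target throughout (ring C1 ketone to C6; chain C1' to C12', with the lactone on C9'–C12'). The facial sense of the CBS reduction is assigned on the assumption that the methoxy-bearing C3 flank of the C4 carbonyl behaves as the larger group. Silyl ethers 9 and 10 are moisture-sensitive and are carried forward crude in base-washed glassware.

**Ring fragment**

Step 1
Reactants: 1 2,3,4-trimethoxybenzaldehyde
Product: 2 1,2,3-trimethoxy-4-methylbenzene (2,3,4-trimethoxytoluene)
Conditions: H2 (3 bar), 10% Pd/C, AcOH, HClO4 (cat.), rt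
Reagents that add atoms: none
Why: Catalytic hydrogenolysis of an electron-rich benzaldehyde in acid runs through the benzylic alcohol to the methylarene and leaves the aryl methyl ethers untouched.

Step 2
Reactants: 2 1,2,3-trimethoxy-4-methylbenzene
Product: 4 2,3,4-trimethoxy-5-methylbenzaldehyde, via aryl iminium chloride 3 (not isolated)
Conditions: POCl3, DMF, 80 °C; then aq. NaOAc, rt
Reagents that add atoms: N,N-dimethylformamide (CN(C)C=O); water (O)
Why: Vilsmeier–Haack formylation should go to the one free ring position that is ortho to one methoxy group and para to another (next to the 4-methoxy group of the toluene), and the iminium salt is hydrolysed on work-up.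

Step 3
Reactants: 4 2,3,4-trimethoxy-5-methylbenzaldehyde
Product: 6 2,3,4-trimethoxy-5-methylphenol, via aryl formate 5 (not isolated)
Conditions: mCPBA, NaHCO3, CH2Cl2, 0 °C → rt; evaporate; K2CO3, MeOH, rt
Reagents that add atoms: 3-chloroperoxybenzoic acid (O=C(OO)c1cccc(Cl)c1)
Why: Baeyer–Villiger oxidation of the electron-rich aldehyde (the Dakin-type aryl migration, used here because the ring has no free hydroxyl) gives the aryl formate, which is methanolysed to the phenol.

Step 4
Reactants: 6 2,3,4-trimethoxy-5-methylphenol
Product: 7 2,3,4,4-tetramethoxy-5-methylcyclohexa-2,5-dien-1-one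
Conditions: PhI(OAc)2, MeOH, 0 °C
Reagents that add atoms: methanol (CO)
Why: Oxidative dearomatisation with the trivalent iodine reagent activates the phenol, and methanol is captured at the para carbon that already bears a methoxy group, giving the quinone monoketal whose ketone is the future C4 and whose ketal is the future C1.

Step 5
Reactants: 7 2,3,4,4-tetramethoxy-5-methylcyclohexa-2,5-dien-1-one
Product: 9 (bromomethyl)dimethyl{[(1R)-2,3,4,4-tetramethoxy-5-methylcyclohexa-2,5-dien-1-yl]oxy}silane, via dienol 8 (not isolated)
Conditions: (S)-2-methyl-CBS-oxazaborolidine (0.2 equiv), BH3·SMe2, THF, −30 °C; MeOH, Et3N, evaporate; then BrCH2SiMe2Cl, imidazole, CH2Cl2, 0 °C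
Reagents that add atoms: (bromomethyl)chlorodimethylsilane (C[Si](C)(Cl)CBr)
Why: Corey–Bakshi–Shibata reduction delivers hydride from the catalyst-bound borane to the carbonyl face fixed by coordination of the ketone anti to its bulkier methoxy-substituted C3 flank, which should set the (R)-carbinol (C4), and the acid-labile bis-allylic dienol is capped at once under basic conditions by the chlorosilane that brings C1'.

Step 6
Reactants: 9 (bromomethyl)dimethylsilyl ether of the (R)-dienol
Product: 10 cis-fused oxasilolane (3aR,4S,7aR)-5,5,6,7-tetramethoxy-2,2,4-trimethyl-2,3,3a,4,5,7a-hexahydrobenzo[d][1,2]oxasilole (O4, C1' and the C6 methyl on one face; ketal intact)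
Conditions: Bu3SnH (syringe pump), AIBN (cat.), benzene (0.01 M), 80 °C
Reagents that add atoms: none
Why: Bu3Sn• abstracts bromine from 9 to give a primary α-silyl radical at C1', which adds to C5 of the C5=C6 alkene, and the resulting tertiary C6 radical takes hydrogen from Bu3SnH to carry the chain. The closest known reaction type is the temporary-silicon-tether radical cyclisation of (bromomethyl)dimethylsilyl ethers of cyclic allylic alcohols. The one ring closed is the five-membered oxasilolane O4–Si–C1'–C5–C4, formed in the 5-exo-trig mode and necessarily cis-fused to the carbocycle. C5 is controlled by the tether, whose two-atom O–Si link lets C1' reach only the face that carries O4, and C6 by hydrogen transfer anti to the new ring (its outcome is immaterial because C6 is equilibrated in step 8). The step needs 5-exo attack at C5 in preference to 6-endo attack at C6 or closure onto C3, and this is secured by C5 being the only unsubstituted alkene carbon next to the carbinol (C6 carries methyl, C3 carries methoxy on an electron-rich alkene). Neutral conditions and slow stannane addition protect the bis-allylic ketal and limit premature reduction of the radical.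

Step 7
Reactants: 10 cis-fused oxasilolane
Product: 11 (1R,5S,6S)-6-(hydroxymethyl)-2,3,4,4-tetramethoxy-5-methylcyclohex-2-en-1-ol (syn 1,3-diol; ketal intact)
Conditions: 30% H2O2, KF, KHCO3, THF/MeOH, rt
Reagents that add atoms: hydrogen peroxide (OO)
Why: Tamao–Fleming oxidation: the fluoride-activated, oxygen-substituted silicon takes up peroxide and C1' migrates from Si to O, while the basic medium leaves the ketal and enol ether alone, so the syn 1,3-diol is released with C4 and C5 untouched.

Step 8
Reactants: 11 syn 1,3-diol ketal
Product: 13 (4R,5S,6R)-4-hydroxy-5-(hydroxymethyl)-2,3-dimethoxy-6-methylcyclohex-2-en-1-one (4,5-cis and 5,6-trans), via all-cis enone diol 12 (not isolated)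
Conditions: oxalic acid, THF/H2O, rt; then K2CO3, MeOH, rt
Reagents that add atoms: water (O)
Why: Mild acid hydrolysis of the allylic dimethyl ketal unmasks the C1 ketone as a vinylogous ester, and base-mediated enolisation at C6 (the only α-CH) should then move the methyl to the more stable 5,6-trans arrangement, which has the C5 and C6 groups both pseudo-equatorial and avoids the 1,3-diaxial or axial-C5 penalty of the all-cis isomer.

Step 9
Reactants: 13 5,6-trans enone diol
Product: 14 (4R,5R,6R)-4-hydroxy-5-(iodomethyl)-2,3-dimethoxy-6-methylcyclohex-2-en-1-one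
Conditions: PPh3, I2, imidazole, CH2Cl2, 0 °C
Reagents that add atoms: iodine (II)
Why: Appel-type (Garegg–Samuelsson) iodination activates the unhindered primary hydroxyl much faster than the flanked secondary allylic one, and the medium is too weakly basic to enolise the ketone toward cyclopropane formation.

Step 10
Reactants: 14 iodo alcohol
Product: 15 (4R,5R,6R)-4-[(tert-butyldimethylsilyl)oxy]-5-(iodomethyl)-2,3-dimethoxy-6-methylcyclohex-2-en-1-one (ring fragment)
Conditions: TBSOTf, 2,6-lutidine, CH2Cl2, −78 °C
Reagents that add atoms: tert-butyldimethylsilyl trifluoromethanesulfonate (CC(C)(C)[Si](C)(C)OS(=O)(=O)C(F)(F)F)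
Why: Silylation with the silyl triflate and a hindered pyridine base at low temperature caps the hindered C4 hydroxyl quickly, without enolising the γ-iodo ketone, so that no free OH can later quench the organozinc.

**Chain fragment**

Step 11
Reactants: 16 (R)-epichlorohydrin; 17 trimethylsilylacetylene
Product: 19 (R)-1-chloro-5-(trimethylsilyl)pent-4-yn-2-ol, via lithium acetylide 18 (not isolated)
Conditions: 17, n-BuLi, THF, −78 °C; BF3·OEt2; then 16, −78 °C
Reagents that add atoms: none
Why: The BF3-activated oxirane is opened by the lithium acetylide at its unsubstituted CH2 in an SN2 manner, faster than chloride displacement, so the stereocentre is not touched and stays (R).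

Step 12
Reactants: 19 (R)-1-chloro-5-(trimethylsilyl)pent-4-yn-2-ol
Product: 20 (R)-tert-butyl{[1-chloro-5-(trimethylsilyl)pent-4-yn-2-yl]oxy}dimethylsilane
Conditions: TBSCl, imidazole, DMF, rt
Reagents that add atoms: tert-butylchlorodimethylsilane (CC(C)(C)[Si](C)(C)Cl)
Why: Standard silyl protection placed before alkyne desilylation, so that base cannot close the chlorohydrin to the oxirane too early and no free OH consumes the alane later.

Step 13
Reactants: 20 silyl-protected silylalkyne
Product: 21 (R)-tert-butyl[(1-chloropent-4-yn-2-yl)oxy]dimethylsilane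
Conditions: K2CO3, MeOH, rt
Reagents that add atoms: none
Why: Base-mediated methanolysis of the C(sp)–Si bond (protodesilylation) frees the terminal alkyne while the TBS ether and the primary chloride survive.

Step 14
Reactants: 21 terminal alkyne
Product: 23 (R,E)-tert-butyl[(1-chloro-5-iodo-4-methylpent-4-en-2-yl)oxy]dimethylsilane (C6' to C10'), via alkenylalane 22 (not isolated)
Conditions: Me3Al, Cp2ZrCl2 (0.25 equiv), CH2Cl2, 0 °C → rt; then I2, THF, −30 → 0 °C
Reagents that add atoms: trimethylaluminium (C[Al](C)C); iodine (II)
Why: Negishi zirconium-catalysed carboalumination adds Me–Al syn across the terminal alkyne with methyl on the internal carbon, and iodinolysis of the C–Al bond with retention gives the E-iodoalkene; the silyl ether and primary chloride are tolerated.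

Step 15
Reactants: 23 E-vinyl iodide; 24 (4-iodobut-1-yn-1-yl)trimethylsilane
Product: 26 (R,E)-tert-butyl{[1-chloro-4-methyl-9-(trimethylsilyl)non-4-en-8-yn-2-yl]oxy}dimethylsilane (C2' to C10'), via homopropargylzinc iodide 25 (not isolated)
Conditions: 24, Zn dust (activated: BrCH2CH2Br, TMSCl), THF, 40 °C; then 23, Pd(PPh3)4 (5 mol%), THF, rt
Reagents that add atoms: none
Why: Negishi cross-coupling: zinc inserts into the primary C–I bond of 24, the alkylzinc iodide transmetalates to the alkenylpalladium iodide formed from 23 and zerovalent palladium, and reductive elimination joins C5'–C6' with retention of the E geometry, the alkyl chloride being inert.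

Step 16
Reactants: 26 silyl-capped enyne
Product: 27 (R,E)-tert-butyl[(1-chloro-4-methylnon-4-en-8-yn-2-yl)oxy]dimethylsilane
Conditions: K2CO3, MeOH, rt
Reagents that add atoms: none
Why: Protodesilylation of the alkynylsilane under mild base, as in step 13, leaves the alkene, the TBS ether and the chloride unchanged.

Step 17
Reactants: 27 terminal enyne
Product: 29 (R,4E,8E)-tert-butyl[(1-chloro-9-iodo-4,8-dimethylnona-4,8-dien-2-yl)oxy]dimethylsilane, via alkenylalane 28 (not isolated)
Conditions: Me3Al, Cp2ZrCl2 (0.25 equiv), CH2Cl2, 0 °C → rt; then I2, THF, −30 → 0 °C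
Reagents that add atoms: trimethylaluminium (C[Al](C)C); iodine (II)
Why: A second Negishi carboalumination/iodinolysis sets the C2'=C3' E-iodoalkene by syn methylalumination of the terminal alkyne, and the existing trisubstituted alkene does not react.

Step 18
Reactants: 29 E,E-iododiene silyl ether
Product: 31 (R)-2-[(2E,6E)-7-iodo-2,6-dimethylhepta-2,6-dien-1-yl]oxirane, via chlorohydrin 30 (not isolated)
Conditions: Bu4NF, THF, 0 °C → rt
Reagents that add atoms: none
Why: Fluoride cleaves the Si–O bond and the basic medium lets the freed alkoxide displace the neighbouring chloride (intramolecular Williamson closure), giving the oxirane with the carbinol configuration unchanged.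

Step 19
Reactants: 31 E,E-iododiene oxirane; 32 acetic acid
Product: 35 (S)-5-[(2E,6E)-7-iodo-2,6-dimethylhepta-2,6-dien-1-yl]dihydrofuran-2(3H)-one, via dilithioacetate 33 (not isolated), via hydroxy acid 34 (not isolated)
Conditions: 32, LDA (2 equiv), THF, 0 → 40 °C; then 31, 50 °C; aq. HCl; TsOH (cat.), toluene, rt
Reagents that add atoms: none
Why: The acetic acid dianion opens the terminal oxirane at its CH2 by SN2 attack, and on acidification the γ-hydroxy acid closes to the five-membered lactone without breaking the C9'–O bond, so C9' keeps its configuration.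

Step 20
Reactants: 35 γ-substituted butyrolactone
Product: 37 (3R,5S)-5-[(2E,6E)-7-iodo-2,6-dimethylhepta-2,6-dien-1-yl]-3-methyldihydrofuran-2(3H)-one (chain fragment), via lithium enolate 36 (not isolated)
Conditions: LDA (1.05 equiv), THF, −78 °C; then MeI, −78 °C
Reagents that add atoms: iodomethane (CI)
Why: Kinetic lactone enolate alkylation: iodomethane should approach the planar enolate from the face opposite the γ-substituent to give the trans-3,5-disubstituted lactone, and low temperature with a near-stoichiometric base limits dimethylation and spares the vinyl iodide.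

**Fragment union**

Step 21
Reactants: 15 ring fragment iodide; 37 chain fragment vinyl iodide
Product: 40 target CNP0532375.1, via alkylzinc iodide 38 (not isolated), via silyl ether 39 (not isolated)
Conditions: 15, Zn dust (activated: BrCH2CH2Br, TMSCl), DMF, rt; then 37, Pd2(dba)3 (2.5 mol%), SPhos (10 mol%), THF/DMF, rt; then HF·pyridine, pyridine, 0 °C → rt
Reagents that add atoms: none
Why: Negishi sp3–sp2 coupling: zinc insertion into the primary C1'–I bond gives an alkylzinc iodide that tolerates the ketone, vinylogous ester, silyl ether and lactone, a bulky biarylphosphine on palladium favours reductive elimination over β-hydride loss with retention of the E geometry, and HF·pyridine added before work-up cleaves the C4 silyl ether under acidic conditions that neither epimerise C6 or C11' nor open the lactone.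

**Compound list**
1 | 2,3,4-trimethoxybenzaldehyde | COc1ccc(C=O)c(OC)c1OC | starting material
2 | 1,2,3-trimethoxy-4-methylbenzene | COc1ccc(C)c(OC)c1OC | intermediate
3 | N-[(2,3,4-trimethoxy-5-methylphenyl)methylidene]-N-methylmethanaminium chloride (formed in situ) | COc1c(C=[N+](C)C)cc(C)c(OC)c1OC.[Cl-] | intermediate
4 | 2,3,4-trimethoxy-5-methylbenzaldehyde | COc1c(C=O)cc(C)c(OC)c1OC | intermediate
5 | 2,3,4-trimethoxy-5-methylphenyl formate (formed in situ) | COc1c(OC=O)cc(C)c(OC)c1OC | intermediate
6 | 2,3,4-trimethoxy-5-methylphenol | COc1c(O)cc(C)c(OC)c1OC | intermediate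
7 | 2,3,4,4-tetramethoxy-5-methylcyclohexa-2,5-dien-1-one | COC1=C(OC)C(=O)C=C(C)C1(OC)OC | intermediate
8 | (1R)-2,3,4,4-tetramethoxy-5-methylcyclohexa-2,5-dien-1-ol (formed in situ) | COC1=C(OC)[C@H](O)C=C(C)C1(OC)OC | intermediate
9 | (bromomethyl)dimethyl{[(1R)-2,3,4,4-tetramethoxy-5-methylcyclohexa-2,5-dien-1-yl]oxy}silane | COC1=C(OC)[C@H](O[Si](C)(C)CBr)C=C(C)C1(OC)OC | intermediate
10 | (3aR,4S,7aR)-5,5,6,7-tetramethoxy-2,2,4-trimethyl-2,3,3a,4,5,7a-hexahydrobenzo[d][1,2]oxasilole | COC1=C(OC)[C@@H]2O[Si](C)(C)C[C@@H]2[C@H](C)C1(OC)OC | intermediate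
11 | (1R,5S,6S)-6-(hydroxymethyl)-2,3,4,4-tetramethoxy-5-methylcyclohex-2-en-1-ol | COC1=C(OC)[C@H](O)[C@H](CO)[C@H](C)C1(OC)OC | intermediate
12 | (4R,5S,6S)-4-hydroxy-5-(hydroxymethyl)-2,3-dimethoxy-6-methylcyclohex-2-en-1-one, all-cis (formed in situ) | COC1=C(OC)[C@H](O)[C@H](CO)[C@H](C)C1=O | intermediate
13 | (4R,5S,6R)-4-hydroxy-5-(hydroxymethyl)-2,3-dimethoxy-6-methylcyclohex-2-en-1-one | COC1=C(OC)[C@H](O)[C@H](CO)[C@@H](C)C1=O | intermediate
14 | (4R,5R,6R)-4-hydroxy-5-(iodomethyl)-2,3-dimethoxy-6-methylcyclohex-2-en-1-one | COC1=C(OC)[C@H](O)[C@H](CI)[C@@H](C)C1=O | intermediate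
15 | (4R,5R,6R)-4-[(tert-butyldimethylsilyl)oxy]-5-(iodomethyl)-2,3-dimethoxy-6-methylcyclohex-2-en-1-one | COC1=C(OC)[C@H](O[Si](C)(C)C(C)(C)C)[C@H](CI)[C@@H](C)C1=O | intermediate
16 | (R)-epichlorohydrin | C1[C@@H](O1)CCl | starting material
17 | trimethylsilylacetylene | C#C[Si](C)(C)C | starting material
18 | lithium (trimethylsilyl)acetylide (formed in situ) | [Li]C#C[Si](C)(C)C | intermediate
19 | (R)-1-chloro-5-(trimethylsilyl)pent-4-yn-2-ol | C[Si](C)(C)C#CC[C@@H](O)CCl | intermediate
20 | (R)-tert-butyl{[1-chloro-5-(trimethylsilyl)pent-4-yn-2-yl]oxy}dimethylsilane | C[Si](C)(C)C#CC[C@@H](O[Si](C)(C)C(C)(C)C)CCl | intermediate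
21 | (R)-tert-butyl[(1-chloropent-4-yn-2-yl)oxy]dimethylsilane | C#CC[C@@H](O[Si](C)(C)C(C)(C)C)CCl | intermediate
22 | (E)-alkenyldimethylalane from 21 (formed in situ) | C[Al](C)/C=C(\C)C[C@@H](O[Si](C)(C)C(C)(C)C)CCl | intermediate
23 | (R,E)-tert-butyl[(1-chloro-5-iodo-4-methylpent-4-en-2-yl)oxy]dimethylsilane | I/C=C(\C)C[C@@H](O[Si](C)(C)C(C)(C)C)CCl | intermediate
24 | (4-iodobut-1-yn-1-yl)trimethylsilane | C[Si](C)(C)C#CCCI | starting material
25 | [4-(trimethylsilyl)but-3-yn-1-yl]zinc iodide (formed in situ) | C[Si](C)(C)C#CCC[Zn]I | intermediate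
26 | (R,E)-tert-butyl{[1-chloro-4-methyl-9-(trimethylsilyl)non-4-en-8-yn-2-yl]oxy}dimethylsilane | C[Si](C)(C)C#CCC/C=C(\C)C[C@@H](O[Si](C)(C)C(C)(C)C)CCl | intermediate
27 | (R,E)-tert-butyl[(1-chloro-4-methylnon-4-en-8-yn-2-yl)oxy]dimethylsilane | C#CCC/C=C(\C)C[C@@H](O[Si](C)(C)C(C)(C)C)CCl | intermediate
28 | (E,E)-dienyldimethylalane from 27 (formed in situ) | C[Al](C)/C=C(\C)CC/C=C(\C)C[C@@H](O[Si](C)(C)C(C)(C)C)CCl | intermediate
29 | (R,4E,8E)-tert-butyl[(1-chloro-9-iodo-4,8-dimethylnona-4,8-dien-2-yl)oxy]dimethylsilane | I/C=C(\C)CC/C=C(\C)C[C@@H](O[Si](C)(C)C(C)(C)C)CCl | intermediate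
30 | (R,4E,8E)-1-chloro-9-iodo-4,8-dimethylnona-4,8-dien-2-ol (formed in situ) | I/C=C(\C)CC/C=C(\C)C[C@@H](O)CCl | intermediate
31 | (R)-2-[(2E,6E)-7-iodo-2,6-dimethylhepta-2,6-dien-1-yl]oxirane | I/C=C(\C)CC/C=C(\C)C[C@@H]1CO1 | intermediate
32 | acetic acid | CC(=O)O | starting material
33 | dilithioacetate (formed in situ) | [Li]CC(=O)O[Li] | intermediate
34 | (S,6E,10E)-4-hydroxy-11-iodo-6,10-dimethylundeca-6,10-dienoic acid (formed in situ) | I/C=C(\C)CC/C=C(\C)C[C@@H](O)CCC(=O)O | intermediate
35 | (S)-5-[(2E,6E)-7-iodo-2,6-dimethylhepta-2,6-dien-1-yl]dihydrofuran-2(3H)-one | I/C=C(\C)CC/C=C(\C)C[C@@H]1CCC(=O)O1 | intermediate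
36 | lithium enolate of 35 (formed in situ) | I/C=C(\C)CC/C=C(\C)C[C@@H]1CC=C(O[Li])O1 | intermediate
37 | (3R,5S)-5-[(2E,6E)-7-iodo-2,6-dimethylhepta-2,6-dien-1-yl]-3-methyldihydrofuran-2(3H)-one | I/C=C(\C)CC/C=C(\C)C[C@@H]1C[C@@H](C)C(=O)O1 | intermediate
38 | alkylzinc iodide from 15 (C1'–ZnI; formed in situ) | COC1=C(OC)[C@H](O[Si](C)(C)C(C)(C)C)[C@H](C[Zn]I)[C@@H](C)C1=O | intermediate
39 | C4 tert-butyldimethylsilyl ether of the target (formed in situ) | COC1=C(OC)[C@H](O[Si](C)(C)C(C)(C)C)[C@H](C/C=C(\C)CC/C=C(\C)C[C@@H]2C[C@@H](C)C(=O)O2)[C@@H](C)C1=O | intermediate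
40 | (4R,5R,6R)-4-hydroxy-2,3-dimethoxy-6-methyl-5-{(2E,6E)-3,7-dimethyl-8-[(2S,4R)-4-methyl-5-oxotetrahydrofuran-2-yl]octa-2,6-dien-1-yl}cyclohex-2-en-1-one (CNP0532375.1) | COC1=C(OC)[C@H](O)[C@H](C/C=C(\C)CC/C=C(\C)C[C@@H]2C[C@@H](C)C(=O)O2)[C@@H](C)C1=O | target

**Totals**
Total step count: 21.
Longest linear sequence: 11 steps (steps 1–10 and 21 from 2,3,4-trimethoxybenzaldehyde; the chain branch, steps 11–20 and 21 from (R)-epichlorohydrin, is equally long).

**Steps most likely to fail**

Step 6 (radical cyclisation). The α-silyl radical may be reduced by the stannane before it closes, it may add at C3 or 6-endo at C6, or the labile silyl ether and bis-allylic ketal may decompose on heating. The fallback sets out from dienol 8 and replaces the radical delivery by a hydroxyl-directed carbenoid delivery. Simmons–Smith cyclopropanation in the Furukawa variant (Et2Zn, CH2I2, CH2Cl2, −20 °C) should place the CH2 across C5=C6 from the face of the C4 hydroxyl, the tetrasubstituted dimethoxy alkene being shielded on both flanks, and give the syn cyclopropyl carbinol F3. Hydrolysis of the ketal (oxalic acid, THF/H2O) gives the cyclopropyl enone F4. Homoconjugate opening with iodotrimethylsilane made in the flask (TMSCl, NaI, MeCN, 0 °C) has iodide attack the cyclopropane CH2 and cleave the exocyclic C6–C1' bond that overlaps with the carbonyl, giving the bis(trimethylsilyl) iodo dienol ether F5. Mildly acidic aqueous work-up removes both silyl groups and protonates C6, which should settle in the 5,6-trans arrangement. The route is rejoined at iodo alcohol 14, before step 10.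

Step 5 (CBS reduction and silylation). The catalyst may discriminate poorly between the two sp2 flanks of the carbonyl, or the dienol may aromatise by acid-triggered loss of methanol during the quench. The fallback sets out from dienone 7 and replaces catalytic asymmetric reduction by resolution. Reduction with i-Bu2AlH (THF, −78 °C, Rochelle-salt work-up) gives the racemic dienol F1. Lipase-catalysed acylation (Burkholderia cepacia lipase, vinyl acetate, tert-butyl methyl ether with a trace of Et3N) should, by the empirical rule for secondary alcohols, acylate the (R)-enantiomer, whose larger flank is the methoxy-bearing carbon, to give the (R)-acetate F2. F2 is separated from the unreacted (S)-alcohol on base-washed silica, and methanolysis (K2CO3, MeOH, 0 °C) returns dienol 8, which is silylated as in the second half of step 5 to give 9.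

Step 21 (Negishi union and desilylation). Zinc insertion may stall, the alkylzinc may be protonated, the γ-silyloxy enone may be reduced at the zinc surface, or the alkylpalladium intermediate may lose a β-hydride from C5. The fallback sets out from iodide 15 and vinyl iodide 37 and avoids a preformed organometallic. A nickel-catalysed reductive cross-electrophile coupling (NiI2, 4,4'-di-tert-butyl-2,2'-bipyridine, Mn powder, NaI, DMPU, rt) generates the C1' radical from 15 and captures it on the alkenylnickel species formed from 37. This should give silyl ether 39, where the route is rejoined; HF·pyridine as in step 21 then gives 40.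

**Further compounds**
F1 | step 5 | racemic 2,3,4,4-tetramethoxy-5-methylcyclohexa-2,5-dien-1-ol | COC1=C(OC)C(O)C=C(C)C1(OC)OC
F2 | step 5 | (1R)-2,3,4,4-tetramethoxy-5-methylcyclohexa-2,5-dien-1-yl acetate | COC1=C(OC)[C@H](OC(C)=O)C=C(C)C1(OC)OC
F3 | step 6 | syn cyclopropyl carbinol ketal (CH2 bridging C5 and C6 on the face of the C4 hydroxyl) | COC1=C(OC)[C@H](O)[C@@H]2C[C@]2(C)C1(OC)OC
F4 | step 6 | syn cyclopropyl enone (C1 ketone, C5–C6 cyclopropane cis to the C4 hydroxyl) | COC1=C(OC)[C@H](O)[C@@H]2C[C@]2(C)C1=O
F5 | step 6 | bis(trimethylsilyl) iodo dienol ether (C4–OSiMe3, C1–OSiMe3 enol ether, C5–CH2I) | COC1=C(OC)[C@H](O[Si](C)(C)C)[C@H](CI)C(C)=C1O[Si](C)(C)C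
F0 | step 21 | none | none
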